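## The problem

The target is a 3,3,6-trisubstituted 1,2-dioxane (ring atoms O1, O2, C3, C4, C5, C6). C3 is a peroxyketal carbon carrying a methoxy group and a sixteen-carbon chain, and C6 carries an acetic acid arm. The chain holds a conjugated (E)-enyne three methylenes away from C3 and ends in a methyl ketone, so it is most simply built by joining a terminal alkyne to an (E)-vinyl iodide late in the route. Two stereocentres must be set. C6 has no neighbour to direct it and needs absolute control from outside. C3 is a ketal centre that equilibrates under acid, and since the target has the methoxy group cis to the C6 arm (axial methoxy, both carbon substituents equatorial), C6 can steer C3 thermodynamically but C3 cannot steer C6. The O–O bond will not survive phosphines, hydride reagents, hydrogenation catalysts or stoichiometric low-valent metals. The hydrogen on C6 invites base-induced Kornblum–DeLaMare cleavage, the β-peroxy acid invites retro-oxa-Michael opening, and the peroxyketal is labile to aqueous acid. The feature that opens the chosen disconnection is that C4–C5 is the only ring C–C bond touching neither oxygenated carbon. C3–O2, O2–O1 and O1–C6 can therefore all be made first in an open-chain mixed peroxyketal, and the ring closed afterwards between C4 and C5.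

## Retrosynthesis

**Acid and enyne.** The acid 30 is traced to the primary alcohol 29, and 29 is cut at the C(sp)–C(sp2) bond of the enyne into the terminal alkyne 24 and the (E)-vinyl iodide 28. Cutting the neighbouring C(sp3)–C(sp) bond would call for an acetylide anion, which attacks O–O, and building the alkene by olefination would risk the E geometry next to an enolisable ketone. The Sonogashira cut removes eleven carbons and all chain unsaturation but the alkyne, and asks only that catalytic palladium and copper with an amine leave the peroxyketal alone. The oxidation is placed last so that the β-peroxy acid never meets amine or copper.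

**Vinyl iodide.** Iodide 28 is cut at its C=C bond to aldehyde 27 by a one-carbon Takai homologation, which prefers aldehydes over ketones and gives the E isomer. Aldehyde 27 comes from hydroxy ketone 26, and 26 from the terminal alkene of commercial 25 by Wacker oxidation. Hydrometalation of an alkyne was set aside because it would reduce the ketone.

**Adjustments on the ring.** Alkyne 24 arises from 23 by removal of both silicon groups in one operation. Compound 23 is the thermodynamic C3 epimer of the mixture 22, reached by acid-catalysed ketal exchange, and 22 is the dihydro derivative of the ring alkene 21. Saturation is placed before equilibration because ionisation of 21 at C3 would give an allylic cation and invite transposition.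

**Ring closure (key cut).** The C4=C5 bond of 21 is cut to give the acyclic diene 20, in which a vinyl group on C3 and an enoate alkene on C6 are held together by the C3–O2–O1–C6 tether. Every other ring disconnection breaks a C–O or O–O bond and has to create the peroxide and the ring together. This one lets the peroxide be made in an open chain under SN2 control and asks the forward step only for an olefin metathesis that tolerates O–O and ignores the capped alkyne.

**Peroxyketal tether.** Diene 20 is cut at C3–O2 into the secondary hydroperoxide 12 and the vinyl ketone dimethyl ketal 19. The forward reaction is an acid-catalysed ketal exchange, which keeps one methoxy group on C3 and involves no base, so the base-sensitive C6–H is safe.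

**Hydroperoxide half.** Hydroperoxide 12 comes from its acetone-derived perketal 11, and 11 from displacement of the mesylate 8 by the protected hydroperoxide 10 (made from alkene 9), which forms C6–O1 with inversion. The mesylate leads back through alcohol 7 and the anilinooxy enoate 6 to aldehyde 3 and phosphonate 4 by proline-catalysed α-aminoxylation and olefination; 3 comes from diol 1 via 2. The enoate serves three purposes: it activates C6 for SN2, it suppresses ionisation and allylic scrambling, and it later acts as the sacrificial alkene terminus.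

**Ketal half.** Ketal 19 is traced by dehydrochlorination to the β-chloro ketal 18, then to the ketone 17, which is cut at the acyl C–C bond into acid chloride 15 and the Grignard reagent 16 from the silyl-capped chloroalkyne 14, itself made from 13. The β-chloro ketone is used because a vinyl ketone cannot be ketalised directly without conjugate addition.

## Roads not taken

Alternative 1: This road cuts C4–C5, C6–O1 and O2–C3 at once. In the forward step Mn(OAc)3 (trivalent manganese) oxidises the β-keto ester A2 to its C4 radical, which adds to the alkene A3; the C6 radical captures O2 and the peroxide closes on the ketone to give the 1,2-dioxan-3-ol A1. Its merit is that one step builds the ring from three simple pieces with both oxygens taken from air, and in ring construction it is clearly shorter than the chosen plan. Its weak points for this target are that the C6 radical captures O2 without facial control, so A1 is racemic, that an unactivated monosubstituted alkene such as A3 is a poor radical acceptor in this chemistry, and that the tert-butyl ester on C4 is superfluous and must be excised from a peroxide-bearing ring. The hemiketal must then be exchanged to the methyl ketal and the four-carbon arm turned into the alkyne. Against the shorter ring synthesis the chosen plan sets absolute control of C6 by a catalytic asymmetric step and a skeleton with no carbon to remove.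

Alternative 2: This road cuts O2–C3 and C3–OMe. In acidic methanol the hydroperoxy ketone A5 closes to the peroxyhemiketal and is methylated to A4 under anomeric control. It is biomimetic, needs no metal, forms no ring alkene that must be reduced beside an alkyne, and sets C3 in the ring-forming step. In step count and mildness of ring closure it is at least as good as the chosen plan. Its burden lies in A5: the stereodefined secondary hydroperoxide must be installed by displacement at an unactivated secondary carbon in a chain that already carries the ketone, where elimination competes and the peroxide anion is slow. The chosen plan sets against this a displacement at a vinylogously activated centre and a late, convergent union of two independently made halves. Because this road is so close in merit, its logic is kept as the fallback for the ring closure.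

Alternative 3: This road cuts the cyclobutane C–C bond that becomes C3···C6 and forms C6–O1 and O2–C3. Co(acac)2 (divalent cobalt) and O2 convert the cyclobutanol A7 to an alkoxy radical that fragments to the secondary C6 radical; this captures O2 and the peroxide closes on the new ketone to give the 1,2-dioxan-3-ol A6. It is very short and the regiochemistry of the fragmentation is reliable. For this target it fails on the same point as Alternative 1: C6 is formed from a planar radical, so A6 is racemic and a resolution would be needed; the 1,2-disubstituted cyclobutanol A7 is also not trivial to make. The chosen plan is longer but carries C6 as a single enantiomer from the start.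

Key step: step 14

## Route

Remark on the chemistry: the ring is numbered O1, O2, C3 (peroxyketal carbon), C4, C5, C6 throughout; the target is then (3R,6S), and its methoxy group cis to the C6 arm is taken to be the thermodynamically preferred axial-methoxy arrangement. The descriptor at C6 changes with the neighbouring groups (R in 11, 12, 20 and 21; S in 22–24, 29 and 30) while the spatial arrangement stays the same.

Step 1
Reactants: 1 butane-1,4-diol
Product: 2 4-[(tert-butyldiphenylsilyl)oxy]butan-1-ol
Conditions: TBDPSCl (1 equiv), imidazole, 1 in excess (5 equiv), DMF, 0 °C to rt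
Reagents that add atoms: tert-butyl(chloro)diphenylsilane, CC(C)(C)[Si](Cl)(c1ccccc1)c1ccccc1
Why: Silyl ether formation on a symmetrical diol; the excess of diol keeps the bis-ether low and the unreacted diol is washed out with water.

Step 2
Reactants: 2 4-[(tert-butyldiphenylsilyl)oxy]butan-1-ol
Product: 3 4-[(tert-butyldiphenylsilyl)oxy]butanal
Conditions: TEMPO (10 mol%), PhI(OAc)2 (1.1 equiv), CH2Cl2, rt
Reagents that add atoms: none
Why: Oxoammonium (TEMPO) oxidation of a primary alcohol, which stops at the aldehyde in the absence of water and leaves the silyl ether untouched.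

Step 3
Reactants: 3 4-[(tert-butyldiphenylsilyl)oxy]butanal; 4 trimethyl phosphonoacetate
Product: 6 methyl (S,E)-4-[(phenylamino)oxy]-6-[(tert-butyldiphenylsilyl)oxy]hex-2-enoate, via (S)-2-anilinooxy aldehyde 5 (not isolated)
Conditions: PhNO (1 equiv), D-proline (20 mol%), DMSO, rt; then 4, LiCl, DBU, MeCN, 0 °C
Reagents that add atoms: nitrosobenzene, O=Nc1ccccc1
Why: Proline-catalysed α-aminoxylation (enamine catalysis) followed in the same flask by Horner–Wadsworth–Emmons olefination under Masamune–Roush conditions. The D-proline enamine should be oxygenated on the face that gives the (S)-aldehyde, the mirror image of the established L-proline sense, and the mild base should give the E-enoate without epimerisation.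

Step 4
Reactants: 6 methyl (S,E)-4-[(phenylamino)oxy]-6-[(tert-butyldiphenylsilyl)oxy]hex-2-enoate
Product: 7 methyl (S,E)-4-hydroxy-6-[(tert-butyldiphenylsilyl)oxy]hex-2-enoate
Conditions: Cu(OAc)2·H2O (30 mol%), MeOH, rt
Reagents that add atoms: none
Why: Copper-catalysed N–O bond cleavage of an O-alkyl-N-arylhydroxylamine; the C–O bond is not touched, so the configuration is retained and the enoate is not reduced.

Step 5
Reactants: 7 methyl (S,E)-4-hydroxy-6-[(tert-butyldiphenylsilyl)oxy]hex-2-enoate
Product: 8 methyl (S,E)-4-[(methylsulfonyl)oxy]-6-[(tert-butyldiphenylsilyl)oxy]hex-2-enoate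
Conditions: MsCl, Et3N, CH2Cl2, −20 °C
Reagents that add atoms: methanesulfonyl chloride, CS(=O)(=O)Cl
Why: Sulfonylation of a secondary alcohol with retention; the ester-deactivated allylic mesylate should be stable enough to isolate cold and use at once.

Step 6
Reactants: 9 2,3-dimethylbut-2-ene
Product: 10 2-hydroperoxy-2-methoxypropane (2-methoxyprop-2-yl hydroperoxide)
Conditions: O3, MeOH/CH2Cl2, −78 °C; used as a solution
Reagents that add atoms: ozone, [O-][O+]=O; methanol, CO
Why: Ozonolysis by the Criegee mechanism; the carbonyl oxide from the tetrasubstituted alkene is trapped by methanol to give the α-methoxy hydroperoxide, a hydroperoxide nucleophile whose second oxygen is masked as a ketal.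

Step 7
Reactants: 8 methyl (S,E)-4-[(methylsulfonyl)oxy]-6-[(tert-butyldiphenylsilyl)oxy]hex-2-enoate; 10 2-hydroperoxy-2-methoxypropane
Product: 11 methyl (R,E)-4-[(2-methoxypropan-2-yl)peroxy]-6-[(tert-butyldiphenylsilyl)oxy]hex-2-enoate
Conditions: 10 (2 equiv), CsOH·H2O (1.5 equiv), DMF, 0 °C, short reaction time
Reagents that add atoms: none
Why: SN2 displacement of a secondary sulfonate by a peroxide anion (α-effect nucleophile) with inversion, which sets C6. The centre is a vinylogous α-sulfonyloxy ester, so it is activated for SN2 and closed to ionisation and allylic scrambling; the hydroperoxide is kept in excess over the base so that no free hydroxide remains.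

Step 8
Reactants: 11 methyl (R,E)-4-[(2-methoxypropan-2-yl)peroxy]-6-[(tert-butyldiphenylsilyl)oxy]hex-2-enoate
Product: 12 methyl (R,E)-4-hydroperoxy-6-[(tert-butyldiphenylsilyl)oxy]hex-2-enoate
Conditions: AcOH/THF/H2O (4:2:1), rt
Reagents that add atoms: none
Why: Mild acid hydrolysis of the acyclic perketal, which behaves like a mixed acetone ketal; the C6–O bond is not involved, so the configuration is kept.

Step 9
Reactants: 13 5-chloropent-1-yne
Product: 14 (5-chloropent-1-yn-1-yl)tri(propan-2-yl)silane
Conditions: n-BuLi, THF, −78 °C; then TIPSOTf, −78 °C to rt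
Reagents that add atoms: triisopropylsilyl trifluoromethanesulfonate, CC(C)[Si](OS(=O)(=O)C(F)(F)F)(C(C)C)C(C)C
Why: C-silylation of a lithium acetylide; the bulky cap is what later shields the alkyne from the metathesis catalyst and from diimide.

Step 10
Reactants: 14 (5-chloropent-1-yn-1-yl)tri(propan-2-yl)silane; 15 3-chloropropanoyl chloride
Product: 17 1-chloro-8-(triisopropylsilyl)oct-7-yn-3-one, via alkylmagnesium chloride 16 (not isolated)
Conditions: Mg, THF, reflux; then added to 15 (1.2 equiv), Fe(acac)3 (3 mol%), THF, −78 °C
Reagents that add atoms: none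
Why: Grignard formation from the primary chloride followed by iron-catalysed acylation of the acid chloride, which at −78 °C should be faster than addition to the product ketone or dehydrochlorination.

Step 11
Reactants: 17 1-chloro-8-(triisopropylsilyl)oct-7-yn-3-one
Product: 18 (8-chloro-6,6-dimethoxyoct-1-yn-1-yl)tri(propan-2-yl)silane
Conditions: HC(OMe)3, MeOH, TsOH·H2O (cat.), rt; Et3N quench
Reagents that add atoms: trimethyl orthoformate, COC(OC)OC; methanol, CO
Why: Acid-catalysed ketalisation driven by the orthoester as water scavenger; the β-chloro ketone is ketalised before elimination because a vinyl ketone would add methanol.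

Step 12
Reactants: 18 (8-chloro-6,6-dimethoxyoct-1-yn-1-yl)tri(propan-2-yl)silane
Product: 19 (6,6-dimethoxyoct-7-en-1-yn-1-yl)tri(propan-2-yl)silane
Conditions: KOtBu, THF, 0 °C to rt
Reagents that add atoms: none
Why: E2 dehydrochlorination of a β-chloro ketal, the classical entry to vinyl ketone ketals; only the methylene next to the ketal carbon carries β-hydrogens.

Step 13
Reactants: 12 methyl (R,E)-4-hydroperoxy-6-[(tert-butyldiphenylsilyl)oxy]hex-2-enoate; 19 (6,6-dimethoxyoct-7-en-1-yn-1-yl)tri(propan-2-yl)silane
Product: 20 methyl (R,E)-4-{[3-methoxy-8-(triisopropylsilyl)oct-1-en-7-yn-3-yl]peroxy}-6-[(tert-butyldiphenylsilyl)oxy]hex-2-enoate, both epimers at the ketal carbon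
Conditions: 19 (2 equiv), PPTS (10 mol%), CH2Cl2, 5 Å molecular sieves, 0 °C to rt
Reagents that add atoms: none
Why: Acid-catalysed ketal exchange (peroxyketal formation): the methoxy-stabilised cation from 19 is captured at the ketal carbon by the hydroperoxide and the sieves take up the methanol. No base is present, so the sensitive C6–H is safe.

Step 14
Reactants: 20 methyl (R,E)-4-{[3-methoxy-8-(triisopropylsilyl)oct-1-en-7-yn-3-yl]peroxy}-6-[(tert-butyldiphenylsilyl)oxy]hex-2-enoate (both ketal epimers)
Product: 21 (6R)-3-methoxy-3-[5-(triisopropylsilyl)pent-4-yn-1-yl]-6-{2-[(tert-butyldiphenylsilyl)oxy]ethyl}-3,6-dihydro-1,2-dioxine, both C3 epimers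
Conditions: second-generation Hoveyda–Grubbs catalyst (10 mol%), CH2Cl2 (5 mM), 40 °C
Reagents that add atoms: none
Why: Ring-closing olefin metathesis: the ruthenium benzylidene should exchange first onto the monosubstituted C3 vinyl group, the new alkylidene adds to the enoate alkene in an intramolecular [2+2] step, and cycloreversion forms C4=C5 and a ruthenium ester-carbene that re-enters the cycle by exchange with the vinyl group of another molecule of 20, releasing the ester terminus as an acrylate. The closest known reaction type is ruthenium-catalysed ring-closing metathesis of dienes tethered through a dialkyl peroxide, together with ring closures in which an enoate serves as the sacrificial alkene terminus. The single ring formed, the 3,6-dihydro-1,2-dioxine, closes by joining C4 to C5 across the preformed C3–O2–O1–C6 tether, and the six-membered ring forces the new alkene to be cis. No stereocentre is created: C6 keeps the configuration fixed in step 7 and C3 remains a mixture that step 16 resolves. The step needs diene metathesis to outrun enyne metathesis, which the bulky triisopropylsilyl cap should secure, and ring closure to outrun cross-metathesis, which high dilution, the fully substituted C3 (Thorpe–Ingold effect) and the gauche preference of the C–O–O–C unit favour. The O–O bond should survive because the catalyst is neutral and carries no free phosphine.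

Step 15
Reactants: 21 (6R)-3-methoxy-3-[5-(triisopropylsilyl)pent-4-yn-1-yl]-6-{2-[(tert-butyldiphenylsilyl)oxy]ethyl}-3,6-dihydro-1,2-dioxine (both C3 epimers)
Product: 22 (6S)-3-methoxy-3-[5-(triisopropylsilyl)pent-4-yn-1-yl]-6-{2-[(tert-butyldiphenylsilyl)oxy]ethyl}-1,2-dioxane, both C3 epimers
Conditions: KO2CN=NCO2K (excess), AcOH, CH2Cl2, 0 °C to rt
Reagents that add atoms: none
Why: Diimide reduction, a concerted syn transfer of two hydrogens to the C=C bond that does not cleave O–O. The hindered silyl-capped alkyne should react much more slowly than the cis ring alkene, and the weakly acidic medium avoids the amine-induced Kornblum–DeLaMare opening to which dihydrodioxines are prone.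

Step 16
Reactants: 22 (6S)-3-methoxy-3-[5-(triisopropylsilyl)pent-4-yn-1-yl]-6-{2-[(tert-butyldiphenylsilyl)oxy]ethyl}-1,2-dioxane (both C3 epimers)
Product: 23 (3R,6S)-3-methoxy-3-[5-(triisopropylsilyl)pent-4-yn-1-yl]-6-{2-[(tert-butyldiphenylsilyl)oxy]ethyl}-1,2-dioxane
Conditions: CSA (10 mol%), MeOH/CH2Cl2 (1:4), 0 °C to rt
Reagents that add atoms: methanol, CO
Why: Acid-catalysed ketal exchange through the cyclic peroxycarbenium ion under thermodynamic control. The anomeric effect should place the methoxy group axial with both carbon substituents equatorial, which, with C6 fixed as S, is the 3R epimer.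

Step 17
Reactants: 23 (3R,6S)-3-methoxy-3-[5-(triisopropylsilyl)pent-4-yn-1-yl]-6-{2-[(tert-butyldiphenylsilyl)oxy]ethyl}-1,2-dioxane
Product: 24 2-[(3R,6S)-3-methoxy-3-(pent-4-yn-1-yl)-1,2-dioxan-6-yl]ethan-1-ol
Conditions: Bu4NF (3 equiv), THF, 0 °C to rt
Reagents that add atoms: none
Why: Fluoride-mediated desilylation cleaves the Si–O bond of the silyl ether and the Si–C(sp) bond of the alkynylsilane in one operation; the saturated dialkyl peroxyketal has no activated C–H and should tolerate the mildly basic fluoride.

Step 18
Reactants: 25 dec-9-en-1-ol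
Product: 26 10-hydroxydecan-2-one
Conditions: PdCl2 (10 mol%), CuCl (30 mol%), O2 (1 atm), DMF/H2O (7:1), rt
Reagents that add atoms: water, O
Why: Wacker–Tsuji oxidation of a terminal alkene gives the methyl ketone with Markovnikov selectivity and tolerates the free primary alcohol.

Step 19
Reactants: 26 10-hydroxydecan-2-one
Product: 27 9-oxodecanal
Conditions: TEMPO (10 mol%), PhI(OAc)2 (1.1 equiv), CH2Cl2, rt
Reagents that add atoms: none
Why: Oxoammonium (TEMPO) oxidation of the primary alcohol to the aldehyde under non-aqueous conditions that do not enolise the ketone.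

Step 20
Reactants: 27 9-oxodecanal
Product: 28 (E)-11-iodoundec-10-en-2-one
Conditions: CrCl2 (6 equiv), CHI3 (2 equiv), THF, 0 °C to rt
Reagents that add atoms: iodoform, IC(I)I
Why: Takai iodo-olefination: the geminal dichromium species adds to aldehydes much faster than to ketones and eliminates to the E-vinyl iodide.

Step 21
Reactants: 24 2-[(3R,6S)-3-methoxy-3-(pent-4-yn-1-yl)-1,2-dioxan-6-yl]ethan-1-ol; 28 (E)-11-iodoundec-10-en-2-one
Product: 29 (E)-16-[(3R,6S)-6-(2-hydroxyethyl)-3-methoxy-1,2-dioxan-3-yl]hexadec-10-en-12-yn-2-one
Conditions: Pd(PPh3)4 (5 mol%), CuI (10 mol%), Et3N, THF, degassed, rt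
Reagents that add atoms: none
Why: Sonogashira coupling of a terminal alkyne with a vinyl iodide proceeds at room temperature with retention of the E geometry; dialkyl peroxyketals are expected to tolerate the catalytic zerovalent palladium and monovalent copper.

Step 22
Reactants: 29 (E)-16-[(3R,6S)-6-(2-hydroxyethyl)-3-methoxy-1,2-dioxan-3-yl]hexadec-10-en-12-yn-2-one
Product: 30 2-[(3R,6S)-3-methoxy-3-[(E)-15-oxohexadec-6-en-4-yn-1-yl]-1,2-dioxan-6-yl]acetic acid (CNP0165935.1)
Conditions: TEMPO (20 mol%), PhI(OAc)2 (2.2 equiv), MeCN/pH 7 phosphate buffer (1:1), 0 °C to rt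
Reagents that add atoms: water, O
Why: Oxoammonium (TEMPO) oxidation of the primary alcohol through the aldehyde hydrate to the carboxylic acid. The buffered, metal-free medium should spare the peroxyketal, the enyne and the ketone, and neither stereocentre is touched.

## Compound list

1 | butane-1,4-diol | OCCCCO | starting material
2 | 4-[(tert-butyldiphenylsilyl)oxy]butan-1-ol | OCCCCO[Si](c1ccccc1)(c1ccccc1)C(C)(C)C | intermediate
3 | 4-[(tert-butyldiphenylsilyl)oxy]butanal | O=CCCCO[Si](c1ccccc1)(c1ccccc1)C(C)(C)C | intermediate
4 | trimethyl phosphonoacetate | COC(=O)CP(=O)(OC)OC | starting material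
5 | (S)-2-[(phenylamino)oxy]-4-[(tert-butyldiphenylsilyl)oxy]butanal | c1ccc(cc1)NO[C@H](C=O)CCO[Si](c1ccccc1)(c1ccccc1)C(C)(C)C | intermediate
6 | methyl (S,E)-4-[(phenylamino)oxy]-6-[(tert-butyldiphenylsilyl)oxy]hex-2-enoate | c1ccc(cc1)NO[C@H](/C=C/C(=O)OC)CCO[Si](c1ccccc1)(c1ccccc1)C(C)(C)C | intermediate
7 | methyl (S,E)-4-hydroxy-6-[(tert-butyldiphenylsilyl)oxy]hex-2-enoate | O[C@H](/C=C/C(=O)OC)CCO[Si](c1ccccc1)(c1ccccc1)C(C)(C)C | intermediate
8 | methyl (S,E)-4-[(methylsulfonyl)oxy]-6-[(tert-butyldiphenylsilyl)oxy]hex-2-enoate | CS(=O)(=O)O[C@H](/C=C/C(=O)OC)CCO[Si](c1ccccc1)(c1ccccc1)C(C)(C)C | intermediate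
9 | 2,3-dimethylbut-2-ene | CC(C)=C(C)C | starting material
10 | 2-hydroperoxy-2-methoxypropane | COC(C)(C)OO | intermediate
11 | methyl (R,E)-4-[(2-methoxypropan-2-yl)peroxy]-6-[(tert-butyldiphenylsilyl)oxy]hex-2-enoate | COC(C)(C)OO[C@@H](/C=C/C(=O)OC)CCO[Si](c1ccccc1)(c1ccccc1)C(C)(C)C | intermediate
12 | methyl (R,E)-4-hydroperoxy-6-[(tert-butyldiphenylsilyl)oxy]hex-2-enoate | OO[C@@H](/C=C/C(=O)OC)CCO[Si](c1ccccc1)(c1ccccc1)C(C)(C)C | intermediate
13 | 5-chloropent-1-yne | C#CCCCCl | starting material
14 | (5-chloropent-1-yn-1-yl)tri(propan-2-yl)silane | ClCCCC#C[Si](C(C)C)(C(C)C)C(C)C | intermediate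
15 | 3-chloropropanoyl chloride | ClCCC(Cl)=O | starting material
16 | [5-(triisopropylsilyl)pent-4-yn-1-yl]magnesium chloride | Cl[Mg]CCCC#C[Si](C(C)C)(C(C)C)C(C)C | intermediate
17 | 1-chloro-8-(triisopropylsilyl)oct-7-yn-3-one | ClCCC(=O)CCCC#C[Si](C(C)C)(C(C)C)C(C)C | intermediate
18 | (8-chloro-6,6-dimethoxyoct-1-yn-1-yl)tri(propan-2-yl)silane | ClCCC(OC)(OC)CCCC#C[Si](C(C)C)(C(C)C)C(C)C | intermediate
19 | (6,6-dimethoxyoct-7-en-1-yn-1-yl)tri(propan-2-yl)silane | C=CC(OC)(OC)CCCC#C[Si](C(C)C)(C(C)C)C(C)C | intermediate
20 | methyl (R,E)-4-{[3-methoxy-8-(triisopropylsilyl)oct-1-en-7-yn-3-yl]peroxy}-6-[(tert-butyldiphenylsilyl)oxy]hex-2-enoate, both ketal epimers | C=CC(OC)(CCCC#C[Si](C(C)C)(C(C)C)C(C)C)OO[C@@H](/C=C/C(=O)OC)CCO[Si](c1ccccc1)(c1ccccc1)C(C)(C)C | intermediate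
21 | (6R)-3-methoxy-3-[5-(triisopropylsilyl)pent-4-yn-1-yl]-6-{2-[(tert-butyldiphenylsilyl)oxy]ethyl}-3,6-dihydro-1,2-dioxine, both C3 epimers | COC1(CCCC#C[Si](C(C)C)(C(C)C)C(C)C)C=C[C@@H](CCO[Si](c2ccccc2)(c2ccccc2)C(C)(C)C)OO1 | intermediate
22 | (6S)-3-methoxy-3-[5-(triisopropylsilyl)pent-4-yn-1-yl]-6-{2-[(tert-butyldiphenylsilyl)oxy]ethyl}-1,2-dioxane, both C3 epimers | COC1(CCCC#C[Si](C(C)C)(C(C)C)C(C)C)CC[C@@H](CCO[Si](c2ccccc2)(c2ccccc2)C(C)(C)C)OO1 | intermediate
23 | (3R,6S)-3-methoxy-3-[5-(triisopropylsilyl)pent-4-yn-1-yl]-6-{2-[(tert-butyldiphenylsilyl)oxy]ethyl}-1,2-dioxane | CO[C@@]1(CCCC#C[Si](C(C)C)(C(C)C)C(C)C)CC[C@@H](CCO[Si](c2ccccc2)(c2ccccc2)C(C)(C)C)OO1 | intermediate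
24 | 2-[(3R,6S)-3-methoxy-3-(pent-4-yn-1-yl)-1,2-dioxan-6-yl]ethan-1-ol | CO[C@@]1(CCCC#C)CC[C@@H](CCO)OO1 | intermediate
25 | dec-9-en-1-ol | C=CCCCCCCCCO | starting material
26 | 10-hydroxydecan-2-one | CC(=O)CCCCCCCCO | intermediate
27 | 9-oxodecanal | CC(=O)CCCCCCCC=O | intermediate
28 | (E)-11-iodoundec-10-en-2-one | CC(=O)CCCCCCC/C=C/I | intermediate
29 | (E)-16-[(3R,6S)-6-(2-hydroxyethyl)-3-methoxy-1,2-dioxan-3-yl]hexadec-10-en-12-yn-2-one | CO[C@@]1(CCCC#C/C=C/CCCCCCCC(C)=O)CC[C@@H](CCO)OO1 | intermediate
30 | 2-[(3R,6S)-3-methoxy-3-[(E)-15-oxohexadec-6-en-4-yn-1-yl]-1,2-dioxan-6-yl]acetic acid | CO[C@@]1(CCCC#C/C=C/CCCCCCCC(C)=O)CC[C@@H](CC(=O)O)OO1 | target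

## Step count and risk

Total: 22 steps. Longest linear sequence: 14 steps (steps 1–5, 7, 8, 13–17, 21 and 22, from diol 1).

**Step 14 (key step).** The most likely failure is slow catalyst turnover. The vinyl group sits on a fully substituted carbon and the partner is an electron-poor enoate, so initiation and the ring-closing [2+2] may both be sluggish. Cross-metathesis oligomers or catalyst decay would then take over, and ruthenium hydride species formed on decay could also cleave the O–O bond. The fallback sets out from 7 and 16 and returns at 23; it closes the ring at O2–C3 instead of C4=C5.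
- Hydrogenation of 7 (H2, Pd/C, EtOAc) and acid-catalysed lactonisation would give (R)-5-{2-[(tert-butyldiphenylsilyl)oxy]ethyl}oxolan-2-one F1.
- One equivalent of Grignard reagent 16 at −78 °C would open the lactone to (R)-1-[(tert-butyldiphenylsilyl)oxy]-3-hydroxy-11-(triisopropylsilyl)undec-10-yn-6-one F2.
- MsCl and Et3N would give (R)-1-[(tert-butyldiphenylsilyl)oxy]-6-oxo-11-(triisopropylsilyl)undec-10-yn-3-yl methanesulfonate F3.
- Displacement with 10 and CsOH·H2O in DMF, now at an unactivated secondary carbon, would give with inversion (S)-1-[(tert-butyldiphenylsilyl)oxy]-3-[(2-methoxypropan-2-yl)peroxy]-11-(triisopropylsilyl)undec-10-yn-6-one F4.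
- CSA in MeOH would unmask the hydroperoxide, which adds to the ketone, and the peroxyhemiketal would be methylated under thermodynamic control to give 23 directly.

**Step 7.** Three processes may compete with substitution: E2 elimination of the mesylate to the dienoate, base-induced Kornblum–DeLaMare fragmentation of the product through loss of the ester-activated C6 hydrogen, and conjugate addition of the peroxide anion to the enoate. The fallback sets out from 3 and returns at 11; it installs the peroxide at an unactivated carbon and builds the enoate afterwards under neutral conditions.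
- The aminoxylation of step 3, quenched with NaBH4 instead of the phosphonate, would give (S)-2-[(phenylamino)oxy]-4-[(tert-butyldiphenylsilyl)oxy]butan-1-ol F5.
- Cu(OAc)2 in MeOH would give (S)-4-[(tert-butyldiphenylsilyl)oxy]butane-1,2-diol F6.
- Bu2SnO, then 4-methoxybenzyl chloride and Bu4NI, would protect the primary hydroxyl as (S)-1-[(4-methoxybenzyl)oxy]-4-[(tert-butyldiphenylsilyl)oxy]butan-2-ol F7.
- MsCl and Et3N would give (S)-1-[(4-methoxybenzyl)oxy]-4-[(tert-butyldiphenylsilyl)oxy]butan-2-yl methanesulfonate F8.
- Displacement with 10 and CsOH·H2O in DMF would give with inversion (R)-tert-butyl{3-[(2-methoxypropan-2-yl)peroxy]-4-[(4-methoxybenzyl)oxy]butoxy}diphenylsilane F9.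
- DDQ in CH2Cl2/pH 7 buffer would free (R)-2-[(2-methoxypropan-2-yl)peroxy]-4-[(tert-butyldiphenylsilyl)oxy]butan-1-ol F10.
- Buffered Dess–Martin oxidation would give (R)-2-[(2-methoxypropan-2-yl)peroxy]-4-[(tert-butyldiphenylsilyl)oxy]butanal F11.
- Wittig olefination with the stabilised ylide Ph3P=CHCO2Me in CH2Cl2 would give 11.

**Step 13.** The cation from the vinyl ketal is an alkoxyallyl cation, so the hydroperoxide may be captured at the terminal carbon with allylic transposition. The ketal may also hydrolyse to the enone, or exchange twice to a bis-peroxide. The fallback sets out from 18 and 12 and returns at 20; it carries out the exchange on a saturated ketal and unveils the vinyl group afterwards without base.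
- PhSeNa (from (PhSe)2 and NaBH4 in EtOH) would convert 18 into [6,6-dimethoxy-8-(phenylselanyl)oct-1-yn-1-yl]tri(propan-2-yl)silane F12.
- PPTS-catalysed exchange with 12 would give methyl (R,E)-4-{[3-methoxy-1-(phenylselanyl)-8-(triisopropylsilyl)oct-7-yn-3-yl]peroxy}-6-[(tert-butyldiphenylsilyl)oxy]hex-2-enoate F13.
- Oxidation with NaIO4 and NaHCO3 in aqueous MeOH/THF, followed by syn-elimination of the selenoxide at rt, would give 20.

Further compounds

F1 | step 14 | (R)-5-{2-[(tert-butyldiphenylsilyl)oxy]ethyl}oxolan-2-one | O=C1CC[C@H](CCO[Si](c2ccccc2)(c2ccccc2)C(C)(C)C)O1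
F2 | step 14 | (R)-1-[(tert-butyldiphenylsilyl)oxy]-3-hydroxy-11-(triisopropylsilyl)undec-10-yn-6-one | O[C@H](CCC(=O)CCCC#C[Si](C(C)C)(C(C)C)C(C)C)CCO[Si](c1ccccc1)(c1ccccc1)C(C)(C)C
F3 | step 14 | (R)-1-[(tert-butyldiphenylsilyl)oxy]-6-oxo-11-(triisopropylsilyl)undec-10-yn-3-yl methanesulfonate | CS(=O)(=O)O[C@H](CCC(=O)CCCC#C[Si](C(C)C)(C(C)C)C(C)C)CCO[Si](c1ccccc1)(c1ccccc1)C(C)(C)C
F4 | step 14 | (S)-1-[(tert-butyldiphenylsilyl)oxy]-3-[(2-methoxypropan-2-yl)peroxy]-11-(triisopropylsilyl)undec-10-yn-6-one | COC(C)(C)OO[C@@H](CCC(=O)CCCC#C[Si](C(C)C)(C(C)C)C(C)C)CCO[Si](c1ccccc1)(c1ccccc1)C(C)(C)C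
F5 | step 7 | (S)-2-[(phenylamino)oxy]-4-[(tert-butyldiphenylsilyl)oxy]butan-1-ol | c1ccc(cc1)NO[C@H](CO)CCO[Si](c1ccccc1)(c1ccccc1)C(C)(C)C
F6 | step 7 | (S)-4-[(tert-butyldiphenylsilyl)oxy]butane-1,2-diol | O[C@H](CO)CCO[Si](c1ccccc1)(c1ccccc1)C(C)(C)C
F7 | step 7 | (S)-1-[(4-methoxybenzyl)oxy]-4-[(tert-butyldiphenylsilyl)oxy]butan-2-ol | O[C@H](COCc1ccc(OC)cc1)CCO[Si](c1ccccc1)(c1ccccc1)C(C)(C)C
F8 | step 7 | (S)-1-[(4-methoxybenzyl)oxy]-4-[(tert-butyldiphenylsilyl)oxy]butan-2-yl methanesulfonate | CS(=O)(=O)O[C@H](COCc1ccc(OC)cc1)CCO[Si](c1ccccc1)(c1ccccc1)C(C)(C)C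
F9 | step 7 | (R)-tert-butyl{3-[(2-methoxypropan-2-yl)peroxy]-4-[(4-methoxybenzyl)oxy]butoxy}diphenylsilane | COC(C)(C)OO[C@@H](COCc1ccc(OC)cc1)CCO[Si](c1ccccc1)(c1ccccc1)C(C)(C)C
F10 | step 7 | (R)-2-[(2-methoxypropan-2-yl)peroxy]-4-[(tert-butyldiphenylsilyl)oxy]butan-1-ol | COC(C)(C)OO[C@@H](CO)CCO[Si](c1ccccc1)(c1ccccc1)C(C)(C)C
F11 | step 7 | (R)-2-[(2-methoxypropan-2-yl)peroxy]-4-[(tert-butyldiphenylsilyl)oxy]butanal | COC(C)(C)OO[C@@H](C=O)CCO[Si](c1ccccc1)(c1ccccc1)C(C)(C)C
F12 | step 13 | [6,6-dimethoxy-8-(phenylselanyl)oct-1-yn-1-yl]tri(propan-2-yl)silane | COC(CC[Se]c1ccccc1)(OC)CCCC#C[Si](C(C)C)(C(C)C)C(C)C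
F13 | step 13 | methyl (R,E)-4-{[3-methoxy-1-(phenylselanyl)-8-(triisopropylsilyl)oct-7-yn-3-yl]peroxy}-6-[(tert-butyldiphenylsilyl)oxy]hex-2-enoate, both ketal epimers | COC(CC[Se]c1ccccc1)(CCCC#C[Si](C(C)C)(C(C)C)C(C)C)OO[C@@H](/C=C/C(=O)OC)CCO[Si](c1ccccc1)(c1ccccc1)C(C)(C)C
A1 | alternative 1 | tert-butyl 3-hydroxy-6-(2-methoxy-2-oxoethyl)-3-{4-[(tert-butyldiphenylsilyl)oxy]butyl}-1,2-dioxane-4-carboxylate (racemic, target-series enantiomer drawn, C4 epimers) | O[C@@]1(CCCCO[Si](c2ccccc2)(c2ccccc2)C(C)(C)C)C(C(=O)OC(C)(C)C)C[C@@H](CC(=O)OC)OO1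
A2 | alternative 1 | tert-butyl 7-[(tert-butyldiphenylsilyl)oxy]-3-oxoheptanoate | CC(C)(C)OC(=O)CC(=O)CCCCO[Si](c1ccccc1)(c1ccccc1)C(C)(C)C
A3 | alternative 1 | methyl but-3-enoate | C=CCC(=O)OC
A4 | alternative 2 | tert-butyl{2-[(3R,6S)-3-methoxy-3-(pent-4-yn-1-yl)-1,2-dioxan-6-yl]ethoxy}diphenylsilane | CO[C@@]1(CCCC#C)CC[C@@H](CCO[Si](c2ccccc2)(c2ccccc2)C(C)(C)C)OO1
A5 | alternative 2 | (S)-1-[(tert-butyldiphenylsilyl)oxy]-3-hydroperoxyundec-10-yn-6-one | OO[C@@H](CCC(=O)CCCC#C)CCO[Si](c1ccccc1)(c1ccccc1)C(C)(C)C
A6 | alternative 3 | 3-[5-(trimethylsilyl)pent-4-yn-1-yl]-6-{2-[(tert-butyldiphenylsilyl)oxy]ethyl}-1,2-dioxan-3-ol (racemic, target-series enantiomer drawn) | O[C@@]1(CCCC#C[Si](C)(C)C)CC[C@@H](CCO[Si](c2ccccc2)(c2ccccc2)C(C)(C)C)OO1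
A7 | alternative 3 | 1-[5-(trimethylsilyl)pent-4-yn-1-yl]-2-{2-[(tert-butyldiphenylsilyl)oxy]ethyl}cyclobutan-1-ol | OC1(CCCC#C[Si](C)(C)C)CCC1CCO[Si](c1ccccc1)(c1ccccc1)C(C)(C)C
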